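**Strategy.** Ring B (C5–C6–C7=C8–C9–C10) is a cyclohexene retron: diene C6=C7–C8=C9, carrying the C13 side chain on C9, plus the E-enal C5=C10. A temporary diethylsilyl bridge joins diene carbon C7 to the enol oxygen on C3 of the dienophile, so that a type 2 intramolecular Diels–Alder reaction of an acyclic triene aldehyde forms C5–C6 and C9–C10 in one operation. The E-alkene gives the trans C5-H/C10-CH3 relation. The tether forces C4 under the diene, which places the C9 chain cis to the C10 methyl. Fluoride then excises silicon (C7–H), while the freed C3 enolate closes ring A on the C1 aldehyde.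

Key step: step 9

Remark: all atoms carry labdane numbers; the (R) catalyst in step 9 is assigned on the assumption that this enal shows the face preference known for α-branched enals with this catalyst family, and the (S) catalyst would be used if the sense proves opposite.

Step 1
Reactants: 1 (S)-citronellol
Product: 2 (S)-tert-butyl[(3,7-dimethyloct-6-en-1-yl)oxy]dimethylsilane
Conditions: TBSCl, imidazole, CH2Cl2, 0 °C → rt
Reagents that add atoms: tert-butyldimethylsilyl chloride, CC(C)(C)[Si](C)(C)Cl
Why: Silyl ether formation at the only hydroxyl masks O15 for the organolithium, ylide and Lewis acid steps; C13 (S) comes from the chiral pool and is not touched here or later.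

Step 2
Reactants: 2 (S)-tert-butyl[(3,7-dimethyloct-6-en-1-yl)oxy]dimethylsilane
Product: 4 (S)-6-(tert-butyldimethylsilyloxy)-4-methylhexanal, via ozonide 3 (not isolated)
Conditions: O3, CH2Cl2, −78 °C; then PPh3, −78 °C → rt
Reagents that add atoms: ozone, [O-][O+]=O
Why: Ozonolysis with reductive work-up cleaves the trisubstituted alkene, via the secondary ozonide, to the aldehyde whose carbonyl carbon becomes C9.

Step 3
Reactants: 4 (S)-6-(tert-butyldimethylsilyloxy)-4-methylhexanal; 5 2-(triphenylphosphoranylidene)propanal
Product: 6 (S,E)-8-(tert-butyldimethylsilyloxy)-2,6-dimethyloct-2-enal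
Conditions: toluene, 90 °C
Reagents that add atoms: none
Why: Wittig olefination with the formyl-stabilised, α-methyl ylide adds C8, its methyl C17 and C7 and should give the E enal under the thermodynamic control typical of stabilised ylides.

Step 4
Reactants: 6 (S,E)-8-(tert-butyldimethylsilyloxy)-2,6-dimethyloct-2-enal
Product: 7 (S,E)-tert-butyl[(3,7-dimethylnon-6-en-8-yn-1-yl)oxy]dimethylsilane
Conditions: Me3SiCHN2, n-BuLi, THF, −78 °C → rt
Reagents that add atoms: (trimethylsilyl)diazomethane, C[Si](C)(C)C=[N+]=[N-]
Why: Colvin rearrangement (1,2-addition of the lithiated silyl diazomethane, Peterson-type loss of silanolate, then 1,2-hydride shift of the alkylidene carbene with loss of N2) turns the aldehyde into the terminal alkyne carbon C6 without exposing the enal to methoxide and without changing the alkene geometry.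

Step 5
Reactants: 8 4-(2-methylprop-1-en-1-yl)morpholine; 9 acetyl chloride
Product: 11 2,2-dimethyl-3-oxobutanal, via acyl iminium chloride 10 (not isolated)
Conditions: Et2O, 0 °C → rt; then H2O, aq. HCl, rt
Reagents that add atoms: water, O
Why: Stork enamine C-acylation at the β-carbon of the isobutyraldehyde enamine, which cannot re-form an enamine, gives the iminium salt that water hydrolyses to the non-enolisable keto aldehyde holding C2, C3, C4 (with both methyls) and C5.

Step 6
Reactants: 11 2,2-dimethyl-3-oxobutanal; 5 2-(triphenylphosphoranylidene)propanal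
Product: 12 (E)-2,4,4-trimethyl-5-oxohex-2-enal
Conditions: toluene, 100 °C
Reagents that add atoms: none
Why: Wittig olefination is chemoselective for the aldehyde over the hindered ketone and should place the formyl group (C1) trans to the tert-alkyl carbon C4 (E), the geometry that later fixes H-5 trans to the C10 methyl.

Step 7
Reactants: 12 (E)-2,4,4-trimethyl-5-oxohex-2-enal
Product: 13 (E)-5-[(diethylsilyl)oxy]-2,4,4-trimethylhexa-2,5-dienal
Conditions: Et2SiHCl, NaI, Et3N, MeCN, 0 °C → rt; used without chromatography
Reagents that add atoms: chlorodiethylsilane, CC[SiH](Cl)CC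
Why: Soft enolisation with the iodosilane formed in situ silylates the methyl ketone on oxygen at its only enolisable side (C2; C4 is quaternary and the enal has no γ-hydrogen), giving the Si–H enol ether (silyl enol ether formation).

Step 8
Reactants: 7 (S,E)-tert-butyl[(3,7-dimethylnon-6-en-8-yn-1-yl)oxy]dimethylsilane; 13 (E)-5-[(diethylsilyl)oxy]-2,4,4-trimethylhexa-2,5-dienal
Product: 14 (E)-5-{[diethyl((3E,7S)-9-(tert-butyldimethylsilyloxy)-3,7-dimethylnona-1,3-dien-2-yl)silyl]oxy}-2,4,4-trimethylhexa-2,5-dienal (Et2Si bridging C7 and the C3 enol oxygen)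
Conditions: [Cp*Ru(MeCN)3]PF6 (3 mol %), CH2Cl2, 0 °C → rt
Reagents that add atoms: none
Why: Cationic ruthenium-catalysed hydrosilylation of the terminal alkyne proceeds with Markovnikov regiochemistry (silicon on the internal carbon C7, hydrogen on C6), the known bias of this catalyst for terminal alkynes with alkoxy(dialkyl)silanes, and so builds the 2-silyl-1,3-diene and the C7–Si–O–C3 tether in one addition that should leave aldehyde and alkenes untouched.

Step 9
Reactants: 14 tethered triene aldehyde
Product: 15 bridged cycloadduct: ring B cyclohexene with C10 (CH3, CHO), H-5 trans to the C10 methyl, C9 chain cis to the C10 methyl, and a C7–SiEt2–O–C3(=CH2)–C4(CH3)2–C5 bridge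
Conditions: (R)-3,3-diphenyl-1-(o-tolyl)tetrahydro-1H,3H-pyrrolo[1,2-c][1,3,2]oxazaborole (20 mol %), Tf2NH (18 mol %), CH2Cl2 (0.01 M), −78 → −20 °C; Et3N quench
Reagents that add atoms: none
Why: Coordination of the formyl oxygen to the chiral oxazaborolidinium ion lowers the LUMO of the E-enal, and the tethered 2-silyl diene adds in a concerted, asynchronous [4+2] cycloaddition that forms C5–C6 and C9–C10 together (type 2 intramolecular Diels–Alder reaction with a temporary silicon tether, closest to oxazaborolidinium-catalysed Diels–Alder reactions of α-branched enals). Ring B closes as the cyclohexene of the cycloaddition, and the temporary seven-membered oxasilacycle (C7–Si–O–C3–C4–C5–C6) closes as a consequence of the C5–C6 bond, giving a bridged bicyclo[4.3.1] skeleton with the bridgehead C7=C8 alkene. C5 and C10 are set relative to each other by suprafacial addition to the E-alkene (H-5 trans to the C10 methyl, C4 cis to it). C9 is set by the E-diene together with the tether, which can span C7 and C4 only when C4 lies under the diene, so the formyl group is exo and the C9 chain ends cis to the C10 methyl and to C4. The absolute sense (addition to the Si face of C10 and the Re face of C5) must come from the catalyst because C13 is too remote to bias the faces. Regiochemistry needs no further control, since the short tether allows only the C5–C6/C9–C10 pairing.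

Step 10
Reactants: 15 bridged cycloadduct
Product: 17 (13S)-15-hydroxy-ent-labda-1,7-dien-3-one, via fluorosilyl ketol 16 (not isolated)
Conditions: Bu4NF·3H2O (6 equiv), THF, 0 → 65 °C
Reagents that add atoms: none
Why: Fluoride cleaves the Si–O enol ether bond, the freed C2 enolate closes ring A on the C1 aldehyde (aldol addition, 6-enolexo) and the hydroxide generated drives E1cB dehydration to the enone, while the now activated fluorosilane on C7 undergoes protodesilylation with retention of the C7=C8 position and the primary silyl ether is cleaved; no stereocenter is formed.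

Step 11
Reactants: 17 (13S)-15-hydroxy-ent-labda-1,7-dien-3-one
Product: 19 (13S)-2,15-dihydroxy-ent-labd-7-en-3-one (2-OH equatorial, anti to the C10 methyl), via dilithium enolate 18 (not isolated)
Conditions: LiBH(s-Bu)3 (2.2 equiv), THF, −78 °C; then 3-phenyl-2-(phenylsulfonyl)oxaziridine, −78 → −40 °C
Reagents that add atoms: 3-phenyl-2-(phenylsulfonyl)oxaziridine, O=S(=O)(N1OC1c1ccccc1)c1ccccc1
Why: Conjugate hydride addition to the β-unsubstituted enone (1,2-attack is blocked by the C4 gem-dimethyl group) gives the C2=C3 enolate regiospecifically, and the oxaziridine transfers oxygen to C2 on the face anti to the axial C10 methyl, giving the equatorial 2-hydroxyl (enolate hydroxylation).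

Step 12
Reactants: 19 (13S)-2,15-dihydroxy-ent-labd-7-en-3-one
Product: 20 (13S)-ent-labd-7-ene-2α,3α,15-triol (2-OH and 3-OH cis, both anti to the C10 methyl)
Conditions: LiBH(s-Bu)3 (3.5 equiv), THF, −78 → −20 °C; H2O work-up
Reagents that add atoms: none
Why: The bulky trialkylborohydride attacks the C3 ketone along the equatorial trajectory, avoiding the axial hydrogens at C1 and C5, and so should give the axial 3-hydroxyl cis to the 2-hydroxyl and anti to the C10 methyl (stereoselective ketone reduction).

Step 13
Reactants: 20 (13S)-ent-labd-7-ene-2α,3α,15-triol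
Product: 21 target, (13S)-ent-labd-7-ene-2α,3α,15-triol 2,15-diacetate
Conditions: Ac2O (2.2 equiv), pyridine, CH2Cl2, 0 °C
Reagents that add atoms: acetic anhydride, CC(=O)OC(C)=O
Why: Acylation differentiates the hydroxyls by hindrance, the primary O15 and the equatorial O2 reacting well before the axial, neopentyl O3 flanked by the gem-dimethyl group, and the equatorial 2-acetate is also the thermodynamically preferred monoester of the cis-diol (selective esterification).

**Compound list**

1 | (S)-citronellol | OCC[C@@H](C)CCC=C(C)C | starting material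
2 | (S)-tert-butyl[(3,7-dimethyloct-6-en-1-yl)oxy]dimethylsilane | CC(C)(C)[Si](C)(C)OCC[C@@H](C)CCC=C(C)C | intermediate
3 | ozonide of 2 (3-substituted 5,5-dimethyl-1,2,4-trioxolane) | CC(C)(C)[Si](C)(C)OCC[C@@H](C)CCC1OOC(C)(C)O1 | intermediate (not isolated)
4 | (S)-6-(tert-butyldimethylsilyloxy)-4-methylhexanal | CC(C)(C)[Si](C)(C)OCC[C@@H](C)CCC=O | intermediate
5 | 2-(triphenylphosphoranylidene)propanal | CC(C=O)=P(c1ccccc1)(c1ccccc1)c1ccccc1 | starting material
6 | (S,E)-8-(tert-butyldimethylsilyloxy)-2,6-dimethyloct-2-enal | CC(C)(C)[Si](C)(C)OCC[C@@H](C)CC/C=C(\C)C=O | intermediate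
7 | (S,E)-tert-butyl[(3,7-dimethylnon-6-en-8-yn-1-yl)oxy]dimethylsilane | CC(C)(C)[Si](C)(C)OCC[C@@H](C)CC/C=C(\C)C#C | intermediate
8 | 4-(2-methylprop-1-en-1-yl)morpholine | CC(C)=CN1CCOCC1 | starting material
9 | acetyl chloride | CC(=O)Cl | starting material
10 | 4-(2,2-dimethyl-3-oxobutylidene)morpholin-4-ium chloride | CC(=O)C(C)(C)C=[N+]1CCOCC1.[Cl-] | intermediate (not isolated)
11 | 2,2-dimethyl-3-oxobutanal | CC(=O)C(C)(C)C=O | intermediate
12 | (E)-2,4,4-trimethyl-5-oxohex-2-enal | O=C/C(C)=C/C(C)(C)C(C)=O | intermediate
13 | (E)-5-[(diethylsilyl)oxy]-2,4,4-trimethylhexa-2,5-dienal | O=C/C(C)=C/C(C)(C)C(=C)O[SiH](CC)CC | intermediate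
14 | silicon-tethered triene aldehyde (Et2Si on C7 of the (3E,7S)-diene and on the C3 enol oxygen of the E-enal) | CC(C)(C)[Si](C)(C)OCC[C@@H](C)CC/C=C(\C)C(=C)[Si](CC)(CC)OC(=C)C(C)(C)/C=C(\C)C=O | intermediate
15 | bridged cycloadduct (ring B with C7–SiEt2–O–C3(=CH2)–C4 bridge; H-5 trans, C9 chain cis to the C10 methyl) | CC(C)(C)[Si](C)(C)OCC[C@@H](C)CC[C@@H]1C(C)=C2C[C@H](C(C)(C)C(=C)O[Si]2(CC)CC)[C@@]1(C)C=O | intermediate
16 | fluorosilyl ketol (1-hydroxy-3-ketone of ring A, C7–SiEt2F, O15–TBS) | CC(C)(C)[Si](C)(C)OCC[C@@H](C)CC[C@@H]1C(C)=C([Si](F)(CC)CC)C[C@@H]2C(C)(C)C(=O)CC(O)[C@@]12C | intermediate (not isolated)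
17 | (13S)-15-hydroxy-ent-labda-1,7-dien-3-one | OCC[C@@H](C)CC[C@@H]1C(C)=CC[C@@H]2C(C)(C)C(=O)C=C[C@@]12C | intermediate
18 | dilithium C2=C3 enolate / O15 alkoxide of the 1,2-dihydro ketone | [Li]OCC[C@@H](C)CC[C@@H]1C(C)=CC[C@@H]2C(C)(C)C(O[Li])=CC[C@@]12C | intermediate (not isolated)
19 | (13S)-2,15-dihydroxy-ent-labd-7-en-3-one (2-OH anti to the C10 methyl) | OCC[C@@H](C)CC[C@@H]1C(C)=CC[C@@H]2C(C)(C)C(=O)[C@@H](O)C[C@@]12C | intermediate
20 | (13S)-ent-labd-7-ene-2α,3α,15-triol | OCC[C@@H](C)CC[C@@H]1C(C)=CC[C@@H]2C(C)(C)[C@@H](O)[C@@H](O)C[C@@]12C | intermediate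
21 | (13S)-ent-labd-7-ene-2α,3α,15-triol 2,15-diacetate (CNP0144124.1) | CC(=O)OCC[C@@H](C)CC[C@@H]1C(C)=CC[C@@H]2C(C)(C)[C@@H](O)[C@@H](OC(C)=O)C[C@@]12C | target

**Count.** Total steps: 13. Longest linear sequence: 10 (steps 1–4 and 8–13).

**Steps most likely to fail**

Step 9. The hindered, β-tert-alkyl enal may bind the bulky boron catalyst poorly, so that cycloaddition is slow or the two faces are not discriminated; an uncatalysed background reaction would erode control further. Fallback (a covalent auxiliary in place of the chiral Lewis acid; it sets out from 14 and comes back at 17): treating 14 with anti-2,4-bis(trimethylsilyloxy)pentane (the single antipode that leads to 17) and catalytic Me3SiOTf in CH2Cl2 at −78 °C should give the C2-symmetric dioxane acetal F1. The same silyl triflate ionises the acetal to an alkoxy-substituted vinyl oxocarbenium ion, whose tethered ionic Diels–Alder reaction is biased by the chiral alkoxy chain and should give the adduct acetal F2; the sense of induction would be established on the first run. PPTS in wet acetone then unmasks the aldehyde and hydrolyses the enol ether to the keto aldehyde silanol F3. Bu4NF as in step 10 (aldol condensation, protodesilylation, loss of the silyl ether) leads to 17.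

Step 8. The cationic ruthenium catalyst may reduce or hydrosilylate the enal or the enol ether alkene of 13, or the conjugated enyne may lose the Markovnikov preference and give the terminal vinylsilane. Fallback (stoichiometric organolithium construction of the C7–Si bond; it sets out from 7 and 12 and comes back at 14): bromoboration of 7 with B-bromo-9-borabicyclo[3.3.1]nonane (CH2Cl2, 0 °C) and protonolysis with AcOH gives the 2-bromo-1,3-diene F4. Bromine–lithium exchange with t-BuLi (Et2O, −78 °C) and quenching with excess Et2SiCl2 gives the dienyl(chloro)diethylsilane F5. Soft enolisation of 12 with this chlorosilane, NaI and Et3N in MeCN then gives 14 directly, by-passing 13.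

Step 10. Under the strongly basic fluoride the aldol may revert or the aldehyde may decompose before ring closure, and dehydration or protodesilylation may stop part-way, giving mixtures. Fallback (Lewis acid closure in separate stages; it sets out from 15 and comes back at 17): BF3·OEt2 in CH2Cl2 at −78 °C promotes the intramolecular Mukaiyama aldol addition of the enol silyl ether to the aldehyde and gives ketol 16, now isolated. Mesylation (MsCl, Et3N) and elimination with DBU give the silylated enone F6. Buffered fluoride (Bu4NF, AcOH, DMF, 70 °C) then effects only protodesilylation at C7 and loss of the silyl ether, arriving at 17.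

**Further compounds**

F1 | step 9 | trans-4,6-dimethyl-1,3-dioxane acetal of 14 (the SMILES of F1 and F2 omit the configuration of the auxiliary) | CC(C)(C)[Si](C)(C)OCC[C@@H](C)CC/C=C(\C)C(=C)[Si](CC)(CC)OC(=C)C(C)(C)/C=C(\C)C1OC(C)CC(C)O1
F2 | step 9 | cycloadduct acetal (15 with the formyl group as the trans-4,6-dimethyl-1,3-dioxane) | CC(C)(C)[Si](C)(C)OCC[C@@H](C)CC[C@@H]1C(C)=C2C[C@H](C(C)(C)C(=C)O[Si]2(CC)CC)[C@@]1(C)C3OC(C)CC(C)O3
F3 | step 9 | keto aldehyde silanol (ring B with C10 CHO, C5 2-methyl-3-oxobutan-2-yl, C7 SiEt2OH) | CC(C)(C)[Si](C)(C)OCC[C@@H](C)CC[C@@H]1C(C)=C([Si](O)(CC)CC)C[C@H](C(C)(C)C(C)=O)[C@@]1(C)C=O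
F4 | step 8 | (S,E)-[(8-bromo-3,7-dimethylnona-6,8-dien-1-yl)oxy](tert-butyl)dimethylsilane | CC(C)(C)[Si](C)(C)OCC[C@@H](C)CC/C=C(\C)C(Br)=C
F5 | step 8 | chloro(diethyl)[(3E,7S)-9-(tert-butyldimethylsilyloxy)-3,7-dimethylnona-1,3-dien-2-yl]silane | CC(C)(C)[Si](C)(C)OCC[C@@H](C)CC/C=C(\C)C(=C)[Si](Cl)(CC)CC
F6 | step 10 | silylated dienone (17 with C7–SiEt2F and O15–TBS) | CC(C)(C)[Si](C)(C)OCC[C@@H](C)CC[C@@H]1C(C)=C([Si](F)(CC)CC)C[C@@H]2C(C)(C)C(=O)C=C[C@@]12C
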